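**Plan**
1. Retrosynthesis: the two C–Br bonds (C3, C5) and the exocyclic C2=CH2 are traced back to cyclohexenone 9 (C3=O, C4=C5); its ring is then cut at C4–C5 (aldol condensation) and at C1–C6 (Michael addition).
2. Enabling feature: the quaternary C6 (CMe2) lies between the chain-bearing C1 and C5, so C5–C6(CH3)2 is an isobutyraldehyde unit. C1–C2–C3–C4 with the side chain is a β-substituted methyl vinyl ketone in which linalool C6 becomes ring C1; the carbocycle, the only ring, is a [3+3] union of the two.
3. Forward: (S)-linalool is silylated, ozonised at its trisubstituted alkene and olefinated to enone 5; step 4 closes the six-membered ring; eight further steps adjust functionality and add only the methylene carbon.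
4. Stereochemistry: C3′ comes from (S)-linalool and C1 from the chiral primary amine in step 4. The C5 oxygen is placed α by hydroxyl-directed epoxidation (steps 5–6) and the C3 oxygen β by hydroxyl-directed hydride delivery (step 10); bromide SN2 then inverts both to 5β-Br and 3α-Br.
5. Convention: ring locants C1–C6 as in line 2; α is the ring face that carries the C1 side chain, β the opposite face.

Key step: step 4

Assumption: the epi-quinine-derived primary amine is taken to deliver the nucleophile to the enone face that gives (5R)-9; the sense would be confirmed on the first run, and the quinidine-derived pseudoenantiomer gives access to the opposite face.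

Step 1
Reactants: 1 (S)-(+)-linalool
Product: 2 (S)-triethyl[(3,7-dimethylocta-1,6-dien-3-yl)oxy]silane
Conditions: Et3SiOTf, 2,6-lutidine, CH2Cl2, −78 °C to 0 °C
Reagents that add atoms: triethylsilyl trifluoromethanesulfonate, CC[Si](CC)(CC)OS(=O)(=O)C(F)(F)F
Why: A silyl triflate with a hindered pyridine base silylates the tertiary allylic alcohol at low temperature (silyl ether protection) and leaves both alkenes and the C3′ stereocentre untouched.

Step 2
Reactants: 2 (S)-triethyl[(3,7-dimethylocta-1,6-dien-3-yl)oxy]silane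
Product: 3 (4S)-4-methyl-4-(triethylsilyloxy)hex-5-enal
Conditions: O3, CH2Cl2, −78 °C, Sudan Red 7B as end-point indicator; then PPh3, −78 °C to rt
Reagents that add atoms: ozone, [O-][O+]=O
Why: Ozonolysis dosed to the dye end point is chemoselective for the electron-rich trisubstituted alkene over the monosubstituted vinyl group beside the silyloxy carbon, and phosphine reduction of the ozonide gives the aldehyde without touching C3′.

Step 3
Reactants: 3 (4S)-4-methyl-4-(triethylsilyloxy)hex-5-enal; 4 1-(triphenylphosphoranylidene)propan-2-one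
Product: 5 (S,E)-7-methyl-7-(triethylsilyloxy)nona-3,8-dien-2-one
Conditions: CH2Cl2, 40 °C
Reagents that add atoms: none
Why: Wittig olefination with the stabilised acylmethylene ylide should give the (E)-enone selectively under neutral conditions that neither desilylate nor epimerise.

Step 4
Reactants: 5 (S,E)-7-methyl-7-(triethylsilyloxy)nona-3,8-dien-2-one; 6 isobutyraldehyde (2-methylpropanal)
Product: 9 (5R)-4,4-dimethyl-5-[(3S)-3-methyl-3-(triethylsilyloxy)pent-4-en-1-yl]cyclohex-2-en-1-one, via Michael keto-aldehyde 7 (not isolated), via cyclic ketol 8 (not isolated)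
Conditions: 9-amino-9-deoxy-epi-quinine (20 mol %), 2-fluorobenzoic acid (40 mol %), 6 (5 equiv), toluene, 40 °C; then removal of excess 6 in vacuo, KOH, MeOH, 0 °C to rt
Reagents that add atoms: none
Why: Proposed new method: the primary amine forms the enamine of 6 and activates 5 as its (E)-iminium ion (or through the protonated quinuclidine), so the fully substituted enamine carbon adds to the enone β-carbon and creates C1–C6 together with the quaternary C6; the closest known reactions are the enamine Michael–aldol (Robinson-type) annulation of isobutyraldehyde with vinyl ketones to 4,4-dimethylcyclohexenones and cinchona primary-amine iminium catalysis of conjugate additions to (E)-β-alkyl enones, which have not been shown together on a β-alkyl enone under catalyst control. Hydrolysis releases keto-aldehyde 7, and KOH then enolises the methyl ketone, whose terminal enolate attacks the neopentyl aldehyde in a 6-(enolendo)-exo-trig aldol that forms C4–C5 and closes the only ring as ketol 8. E1cB dehydration of 8 gives the conjugated enone 9 and makes the sequence irreversible. The single new stereocentre, C1, is set in the Michael step by the catalyst, whose quinoline and quinuclidine units block one face of the iminium ion; the remote C3′ centre exerts no bias, so diastereoselectivity is purely catalyst-controlled. The step needs cross-Michael addition to win over self-condensation and needs a single aldol mode: 6 has only one α-hydrogen and cannot form an aldol condensation product with itself, the aldehyde of 7 has no α-hydrogen and so can only act as the electrophile, and the alternative ketone enolate (towards C2) could close only a four-membered ring. The C3′ silyl ether and vinyl group are inert to both the amine salt and methanolic KOH.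

Step 5
Reactants: 9 (5R)-4,4-dimethyl-5-[(3S)-3-methyl-3-(triethylsilyloxy)pent-4-en-1-yl]cyclohex-2-en-1-one
Product: 10 (1S,5R)-4,4-dimethyl-5-[(3S)-3-methyl-3-(triethylsilyloxy)pent-4-en-1-yl]cyclohex-2-en-1-ol (3α-OH, cis to the chain)
Conditions: NaBH4, CeCl3·7H2O, MeOH, −78 °C
Reagents that add atoms: none
Why: Luche reduction gives clean 1,2-reduction, and hydride adds to the carbonyl face opposite the C1 side chain (axial attack on the half-chair, as with other 5-substituted cyclohexenones), so the new C3 carbinol carries its OH on the α face.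

Step 6
Reactants: 10 (1S,5R)-4,4-dimethyl-5-[(3S)-3-methyl-3-(triethylsilyloxy)pent-4-en-1-yl]cyclohex-2-en-1-ol
Product: 11 (1S,2S,4R,6R)-5,5-dimethyl-4-[(3S)-3-methyl-3-(triethylsilyloxy)pent-4-en-1-yl]-7-oxabicyclo[4.1.0]heptan-2-ol (3α-OH, 4α,5α-epoxide)
Conditions: VO(acac)2 (5 mol %), t-BuOOH (decane solution), CH2Cl2, 0 °C to rt
Reagents that add atoms: tert-butyl hydroperoxide, CC(C)(C)OO
Why: In the vanadium-catalysed epoxidation of allylic alcohols the metal-bound peroxide is delivered to the alkene face of the coordinated hydroxyl, so the 3α-OH places the oxirane on the α face of C4=C5 (the face that alkaline peroxide on 9 would not reach), while the side-chain vinyl group, lacking a free hydroxyl, is not attacked.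

Step 7
Reactants: 11 (1S,2S,4R,6R)-5,5-dimethyl-4-[(3S)-3-methyl-3-(triethylsilyloxy)pent-4-en-1-yl]-7-oxabicyclo[4.1.0]heptan-2-ol
Product: 12 (1R,4R,6R)-5,5-dimethyl-4-[(3S)-3-methyl-3-(triethylsilyloxy)pent-4-en-1-yl]-7-oxabicyclo[4.1.0]heptan-2-one (4α,5α-epoxy ketone)
Conditions: Dess–Martin periodinane, pyridine, CH2Cl2, 0 °C to rt
Reagents that add atoms: none
Why: Dess–Martin oxidation of the secondary alcohol under pyridine-buffered conditions returns the C3 ketone needed for methylenation and leaves the oxirane stereocentres and the silyl ether intact.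

Step 8
Reactants: 12 (1R,4R,6R)-5,5-dimethyl-4-[(3S)-3-methyl-3-(triethylsilyloxy)pent-4-en-1-yl]-7-oxabicyclo[4.1.0]heptan-2-one
Product: 15 (1R,4S,6R)-5,5-dimethyl-3-methylidene-4-[(3S)-3-methyl-3-(triethylsilyloxy)pent-4-en-1-yl]-7-oxabicyclo[4.1.0]heptan-2-one, via Mannich base 13 (not isolated), via methiodide 14 (not isolated)
Conditions: LiN(SiMe3)2, THF, −78 °C; Me2N=CH2 I (Eschenmoser's salt), −78 °C to rt; MeI, CH2Cl2, rt; aq. NaHCO3, rt
Reagents that add atoms: dimethyl(methylidene)ammonium iodide (Eschenmoser's salt), C=[N+](C)C.[I-]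
Why: Only the C2 hydrogens are removable (C4–H lies on the oxirane, C6 is quaternary), so the amide base gives a single enolate whose Mannich reaction, quaternisation and E1cB loss of trimethylamine (Eschenmoser methylenation) install the exocyclic methylene regiospecifically, the transient C2 stereocentre being destroyed.

Step 9
Reactants: 15 (1R,4S,6R)-5,5-dimethyl-3-methylidene-4-[(3S)-3-methyl-3-(triethylsilyloxy)pent-4-en-1-yl]-7-oxabicyclo[4.1.0]heptan-2-one
Product: 16 (3S,5S)-5-hydroxy-4,4-dimethyl-2-methylidene-3-[(3S)-3-methyl-3-(triethylsilyloxy)pent-4-en-1-yl]cyclohexan-1-one (5α-OH)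
Conditions: SmI2 (2.5 equiv), THF–MeOH, −90 °C; pH 7 buffer
Reagents that add atoms: none
Why: Electron transfer from SmI2 to the ketone gives a ketyl that expels the α-oxygen (reductive cleavage of the C4–O bond of an α,β-epoxy ketone), which should be faster at −90 °C than reduction of the enone, and protonation of the samarium enolate at C4 gives the ketol in which the untouched C5–O bond keeps its α configuration.

Step 10
Reactants: 16 (3S,5S)-5-hydroxy-4,4-dimethyl-2-methylidene-3-[(3S)-3-methyl-3-(triethylsilyloxy)pent-4-en-1-yl]cyclohexan-1-one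
Product: 17 (1S,3S,5S)-4,4-dimethyl-6-methylidene-5-[(3S)-3-methyl-3-(triethylsilyloxy)pent-4-en-1-yl]cyclohexane-1,3-diol (3β-OH, 5α-OH)
Conditions: Me4NBH(OAc)3, MeCN–AcOH, −30 °C
Reagents that add atoms: none
Why: In the Evans–Saksena reduction the 5α-hydroxyl exchanges an acetate on boron and the resulting alkoxyborohydride delivers hydride intramolecularly to the α face of the C3 carbonyl, so the new C3 hydroxyl is β (anti-1,3-diol), the configuration that external hydride attacking the β face would not give.

Step 11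
Reactants: 17 (1S,3S,5S)-4,4-dimethyl-6-methylidene-5-[(3S)-3-methyl-3-(triethylsilyloxy)pent-4-en-1-yl]cyclohexane-1,3-diol
Product: 19 triethyl({(3S)-5-[(1S,3R,5R)-3,5-dibromo-2,2-dimethyl-6-methylidenecyclohexyl]-3-methylpent-1-en-3-yl}oxy)silane, via allylic monobromide 18 (not isolated)
Conditions: PPh3, CBr4, CH2Cl2, 0 °C; then further PPh3, CBr4, 40 °C
Reagents that add atoms: tetrabromomethane, BrC(Br)(Br)Br
Why: Appel bromination turns each hydroxyl into an alkoxyphosphonium ion that bromide displaces by SN2 with inversion: the allylic 3β-oxygen reacts first at 0 °C to give the 3α-bromide 18, and on warming the equatorial 5α-oxygen is displaced along the β-axial trajectory, which eclipses the C6–C1 ring bond and not a methyl group, to give the 5β-bromide.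

Step 12
Reactants: 19 triethyl({(3S)-5-[(1S,3R,5R)-3,5-dibromo-2,2-dimethyl-6-methylidenecyclohexyl]-3-methylpent-1-en-3-yl}oxy)silane
Product: 20 (3S)-5-[(1S,3R,5R)-3,5-dibromo-2,2-dimethyl-6-methylidenecyclohexyl]-3-methylpent-1-en-3-ol (CNP0393289.1)
Conditions: HF·pyridine, pyridine, THF, 0 °C
Reagents that add atoms: none
Why: Pyridine-buffered HF·pyridine cleaves the triethylsilyl ether by fluoride attack at silicon under mild, non-basic conditions that should leave the allylic and neopentyl bromides and all four stereocentres unchanged.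

**Compound list**
1 | (S)-(+)-linalool | C=C[C@@](C)(O)CCC=C(C)C | starting material
2 | (S)-triethyl[(3,7-dimethylocta-1,6-dien-3-yl)oxy]silane | C=C[C@@](C)(O[Si](CC)(CC)CC)CCC=C(C)C | intermediate
3 | (4S)-4-methyl-4-(triethylsilyloxy)hex-5-enal | C=C[C@@](C)(O[Si](CC)(CC)CC)CCC=O | intermediate
4 | 1-(triphenylphosphoranylidene)propan-2-one | CC(=O)C=P(c1ccccc1)(c1ccccc1)c1ccccc1 | starting material
5 | (S,E)-7-methyl-7-(triethylsilyloxy)nona-3,8-dien-2-one | C=C[C@@](C)(O[Si](CC)(CC)CC)CC/C=C/C(C)=O | intermediate
6 | isobutyraldehyde (2-methylpropanal) | CC(C)C=O | starting material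
7 | (3R,6S)-2,2,6-trimethyl-3-(2-oxopropyl)-6-(triethylsilyloxy)oct-7-enal (Michael keto-aldehyde) | C=C[C@@](C)(O[Si](CC)(CC)CC)CC[C@H](CC(C)=O)C(C)(C)C=O | intermediate
8 | (5R)-3-hydroxy-4,4-dimethyl-5-[(3S)-3-methyl-3-(triethylsilyloxy)pent-4-en-1-yl]cyclohexan-1-one (cyclic ketol, C3 epimers) | C=C[C@@](C)(O[Si](CC)(CC)CC)CC[C@@H]1CC(=O)CC(O)C1(C)C | intermediate
9 | (5R)-4,4-dimethyl-5-[(3S)-3-methyl-3-(triethylsilyloxy)pent-4-en-1-yl]cyclohex-2-en-1-one | C=C[C@@](C)(O[Si](CC)(CC)CC)CC[C@@H]1CC(=O)C=CC1(C)C | intermediate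
10 | (1S,5R)-4,4-dimethyl-5-[(3S)-3-methyl-3-(triethylsilyloxy)pent-4-en-1-yl]cyclohex-2-en-1-ol | C=C[C@@](C)(O[Si](CC)(CC)CC)CC[C@@H]1C[C@H](O)C=CC1(C)C | intermediate
11 | (1S,2S,4R,6R)-5,5-dimethyl-4-[(3S)-3-methyl-3-(triethylsilyloxy)pent-4-en-1-yl]-7-oxabicyclo[4.1.0]heptan-2-ol | C=C[C@@](C)(O[Si](CC)(CC)CC)CC[C@@H]1C[C@H](O)[C@@H]2O[C@@H]2C1(C)C | intermediate
12 | (1R,4R,6R)-5,5-dimethyl-4-[(3S)-3-methyl-3-(triethylsilyloxy)pent-4-en-1-yl]-7-oxabicyclo[4.1.0]heptan-2-one | C=C[C@@](C)(O[Si](CC)(CC)CC)CC[C@@H]1CC(=O)[C@@H]2O[C@@H]2C1(C)C | intermediate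
13 | 3-[(dimethylamino)methyl] derivative of 12 (Mannich base, epimers at the aminomethyl-bearing carbon) | C=C[C@@](C)(O[Si](CC)(CC)CC)CC[C@@H]1C(CN(C)C)C(=O)[C@@H]2O[C@@H]2C1(C)C | intermediate
14 | trimethylammonium iodide of 13 (methiodide) | C=C[C@@](C)(O[Si](CC)(CC)CC)CC[C@@H]1C(C[N+](C)(C)C)C(=O)[C@@H]2O[C@@H]2C1(C)C.[I-] | intermediate
15 | (1R,4S,6R)-5,5-dimethyl-3-methylidene-4-[(3S)-3-methyl-3-(triethylsilyloxy)pent-4-en-1-yl]-7-oxabicyclo[4.1.0]heptan-2-one | C=C[C@@](C)(O[Si](CC)(CC)CC)CC[C@@H]1C(=C)C(=O)[C@@H]2O[C@@H]2C1(C)C | intermediate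
16 | (3S,5S)-5-hydroxy-4,4-dimethyl-2-methylidene-3-[(3S)-3-methyl-3-(triethylsilyloxy)pent-4-en-1-yl]cyclohexan-1-one | C=C[C@@](C)(O[Si](CC)(CC)CC)CC[C@@H]1C(=C)C(=O)C[C@H](O)C1(C)C | intermediate
17 | (1S,3S,5S)-4,4-dimethyl-6-methylidene-5-[(3S)-3-methyl-3-(triethylsilyloxy)pent-4-en-1-yl]cyclohexane-1,3-diol | C=C[C@@](C)(O[Si](CC)(CC)CC)CC[C@@H]1C(=C)[C@@H](O)C[C@H](O)C1(C)C | intermediate
18 | (1S,3S,5R)-5-bromo-2,2-dimethyl-4-methylidene-3-[(3S)-3-methyl-3-(triethylsilyloxy)pent-4-en-1-yl]cyclohexan-1-ol | C=C[C@@](C)(O[Si](CC)(CC)CC)CC[C@@H]1C(=C)[C@H](Br)C[C@H](O)C1(C)C | intermediate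
19 | triethyl({(3S)-5-[(1S,3R,5R)-3,5-dibromo-2,2-dimethyl-6-methylidenecyclohexyl]-3-methylpent-1-en-3-yl}oxy)silane | C=C[C@@](C)(O[Si](CC)(CC)CC)CC[C@@H]1C(=C)[C@H](Br)C[C@@H](Br)C1(C)C | intermediate
20 | (3S)-5-[(1S,3R,5R)-3,5-dibromo-2,2-dimethyl-6-methylidenecyclohexyl]-3-methylpent-1-en-3-ol | C=C[C@@](C)(O)CC[C@@H]1C(=C)[C@H](Br)C[C@@H](Br)C1(C)C | target

Total steps: 12. Longest linear sequence: 12 steps (1 to 20).

**Steps most likely to fail**

Step 4. The hindered enamine may add too slowly to the β-alkyl enone, or add without useful facial discrimination, so that 9 forms in low conversion or as a mixture of C1 epimers. The fallback uses known chemistry, sets out from aldehyde 3 and returns at 9; the ring then comes from a symmetrical dienone and C1 from a chiral ligand.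
- Pinnick oxidation (NaClO2, NaH2PO4, 2-methylbut-2-ene) would give (4S)-4-methyl-4-(triethylsilyloxy)hex-5-enoic acid F1.
- Coupling with N-hydroxypyridine-2-thione (DCC) would give the Barton ester 2-thioxopyridin-1(2H)-yl (4S)-4-methyl-4-(triethylsilyloxy)hex-5-enoate F2.
- Photolysis of F2 with iodoform (Barton decarboxylative iodination) would give the one-carbon-shorter iodide triethyl{[(3S)-5-iodo-3-methylpent-1-en-3-yl]oxy}silane F3.
- Iodine–zinc exchange with Et2Zn (CuI cat.) would give bis[(3S)-3-methyl-3-(triethylsilyloxy)pent-4-en-1-yl]zinc F4.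
- F4 would be added to commercial 4,4-dimethylcyclohexa-2,5-dien-1-one with Cu(OTf)2 and a chiral BINOL-derived phosphoramidite; this desymmetrising conjugate addition delivers 9 directly.

Step 11. The first-formed allylic bromide may undergo SN2′ transposition or epimerisation by bromide during the slow displacement at the neopentyl C5, and elimination or ring contraction may compete at C5. The fallback sets out from 16 and returns at 19; it masks the methylene so that no allylic bromide exists until the last operation.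
- Conjugate addition of PhSeH (Et3N cat., CH2Cl2, 0 °C) to the exocyclic enone would give the 2-[(phenylselanyl)methyl] ketone F5 (C2 epimers, inconsequential).
- Directed reduction as in step 10 would give the anti-diol selenide F6.
- Double Appel bromination, which can now be driven at higher temperature, would give the dibromo selenide F7.
- H2O2/pyridine at 0 °C would give the selenoxide F8, which undergoes syn-elimination towards C2–H, its only β-hydrogen, to unveil the methylene and give 19 under neutral conditions.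

Step 9. SmI2 may reduce or reductively dimerise the exocyclic enone in competition with oxirane cleavage, or the samarium aldolate may undergo retro-aldol or oxa-Michael reaction. The fallback sets out from 12 and returns at 16; it opens the oxirane before the enone exists.
- Step 8 would be stopped at the Mannich base 13, which is isolated.
- SmI2 reduction of this saturated epoxy ketone would give the 5α-hydroxy amino ketone F9.
- N-Methylation with MeI would give the ammonium iodide F10.
- Aqueous NaHCO3 would then eliminate trimethylamine to give 16.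

**Further compounds**
F1 | step 4 | (4S)-4-methyl-4-(triethylsilyloxy)hex-5-enoic acid | C=C[C@@](C)(O[Si](CC)(CC)CC)CCC(=O)O
F2 | step 4 | 2-thioxopyridin-1(2H)-yl (4S)-4-methyl-4-(triethylsilyloxy)hex-5-enoate | C=C[C@@](C)(O[Si](CC)(CC)CC)CCC(=O)On1ccccc1=S
F3 | step 4 | triethyl{[(3S)-5-iodo-3-methylpent-1-en-3-yl]oxy}silane | C=C[C@@](C)(O[Si](CC)(CC)CC)CCI
F4 | step 4 | bis[(3S)-3-methyl-3-(triethylsilyloxy)pent-4-en-1-yl]zinc | C=C[C@@](C)(O[Si](CC)(CC)CC)CC[Zn]CC[C@](C)(O[Si](CC)(CC)CC)C=C
F5 | step 11 | (3R,5S)-5-hydroxy-4,4-dimethyl-2-[(phenylselanyl)methyl]-3-[(3S)-3-methyl-3-(triethylsilyloxy)pent-4-en-1-yl]cyclohexan-1-one (C2 epimers) | C=C[C@@](C)(O[Si](CC)(CC)CC)CC[C@@H]1C(C[Se]c2ccccc2)C(=O)C[C@H](O)C1(C)C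
F6 | step 11 | (1S,3S,5R)-4,4-dimethyl-6-[(phenylselanyl)methyl]-5-[(3S)-3-methyl-3-(triethylsilyloxy)pent-4-en-1-yl]cyclohexane-1,3-diol (C6 epimers) | C=C[C@@](C)(O[Si](CC)(CC)CC)CC[C@@H]1C(C[Se]c2ccccc2)[C@@H](O)C[C@H](O)C1(C)C
F7 | step 11 | analogue of 19 carrying H and CH2SePh at C2 in place of the methylene (3α,5β-dibromide, C2 epimers) | C=C[C@@](C)(O[Si](CC)(CC)CC)CC[C@@H]1C(C[Se]c2ccccc2)[C@H](Br)C[C@@H](Br)C1(C)C
F8 | step 11 | selenoxide of F7 | C=C[C@@](C)(O[Si](CC)(CC)CC)CC[C@@H]1C(C[Se](=O)c2ccccc2)[C@H](Br)C[C@@H](Br)C1(C)C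
F9 | step 9 | 2-[(dimethylamino)methyl]-5-hydroxy-4,4-dimethyl-3-[(3S)-3-methyl-3-(triethylsilyloxy)pent-4-en-1-yl]cyclohexan-1-one (5α-OH, chain at C3 as in 16, C2 epimers) | C=C[C@@](C)(O[Si](CC)(CC)CC)CC[C@@H]1C(CN(C)C)C(=O)C[C@H](O)C1(C)C
F10 | step 9 | trimethylammonium iodide of F9 (methiodide) | C=C[C@@](C)(O[Si](CC)(CC)CC)CC[C@@H]1C(C[N+](C)(C)C)C(=O)C[C@H](O)C1(C)C.[I-]
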